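The earlier runs and the new flask were generated by integration for an exercise, noise included.

A one-step picture has left-handed substrate coupling away and the excess of right-handed substrate climbing for good, but midnight reads 44.2% at 50.0 min and 33.3% at 90.0 min, so a second step seems to be closing the gap.

| flask | left-handed substrate | right-handed substrate | coupling partner | free catalyst | racemization catalyst | impurity | remark | time |
|---|---|---|---|---|---|---|---|---|
| dusk | 20 mM | 20 mM | 50 mM | 2.2 mM | 50 µM | 11 µM | run made earlier |  |
| winter | 20 mM | 20 mM | 50 mM | 2.2 mM | 200 µM | 11 µM | run made earlier |  |
| midnight | 20 mM | 20 mM | 50 mM | 2.2 mM | 100 µM | 16 µM | run made earlier |  |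
| ochre | 20 mM | 20 mM | 50.0 mM | 2.2 mM | 100 µM | 11 µM |  | 2.5 h |
| violet | 20 mM | 20 mM | 50.0 mM | 2.2 mM | 100 µM | 11 µM |  | 5.0 h |

| run | time / min | right-handed substrate / % | left-handed substrate / % | left-handed product / % |
|---|---|---|---|---|
| dusk | 8.00 | 45 | 28 | 24 |
| dusk | 15.0 | 46 | 22 | 28 |
| dusk | 25.0 | 40 | 16 | 37 |
| dusk | 50.0 | 36 | 9 | 49 |
| dusk | 90.0 | 28 | 9 | 56 |
| winter | 20.0 | 36 | 21 | 34 |
| winter | 40.0 | 25 | 17 | 51 |
| winter | 50.0 | 23 | 14 | 54 |
| winter | 80.0 | 19 | 16 | 65 |
| winter | 90.0 | 16 | 7 | 65 |
| midnight | 20.0 | 42 | 19 | 33 |
| midnight | 40.0 | 33 | 13 | 49 |
| midnight | 50.0 | 31 | 12 | 52 |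
| midnight | 80.0 | 22 | 13 | 56 |
| midnight | 90.0 | 20 | 10 | 64 |

(scatter of a reading: 2 percentage points)

- free catalyst is single-handed; left-handed substrate and right-handed substrate are mirror images of each other, charged as a racemate, each of them at the stated concentration
- what was read earlier has a scatter of 2 percentage points, one standard deviation
- an excess is below zero if the other one leads

- which one finishes higher in excess of right-handed substrate over left-handed substrate among what is left of the two ("neither" within 2 percentage points) (ochre / violet / neither)
- excess of right-handed substrate over left-handed substrate among what is left of the two at the end, ochre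
- excess of right-handed substrate over left-handed substrate among what is left of the two at the end, violet

I run midnight in slow motion. By 20.0 min the left-handed substrate reads 19% against 42% of right-handed substrate, with 33% of left-handed product. From there to 50.0 min the pseudo-first-order coupling constant on the left-handed substrate reads 0.0409 min⁻¹. From 50.0 min to 90.0 min it reads 0.0273 min⁻¹, while the fall of right-handed substrate over the mean gap gives racemization 0.0190 min⁻¹, so in the midnight readings the coupling constant still stands higher than the racemization constant but lower than it read before. While the two substrates stand close, and counting coupling of the left-handed substrate and of no other, the gap, per unit of what remains, opens at the coupling constant over 2 and closes at 2 times the racemization constant times the excess. Setting these equal, the minutes cancel and leave the balance excess, coupling constant over 4 racemization constants, which late in midnight reads 36.0%.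

I take the impurity to remove its own amount of racemization catalyst and let coupling keep falling by the same factor per step of time. That gives my own 13.5% for ochre and 2.38% for violet. The forecast says ochre, with 20% and 5%, which are not my figures, and sees the violet excess fall “as racemization re-equalizes the remainder”.

The flask gives ochre, with 20.8% for ochre and 12.0% for violet.

    coupling partner + free catalyst + left-handed substrate → free catalyst + left-handed product (k = 700 M⁻² min⁻¹)
    coupling partner + free catalyst + right-handed substrate → free catalyst + right-handed product (k = 55.0 M⁻² min⁻¹)
    left-handed substrate + racemization catalyst ⇌ right-handed substrate + racemization catalyst, rate k3*[racemization catalyst]*[left-handed substrate] forward; the back reaction follows from the equilibrium constant (k = 170 M⁻¹ min⁻¹)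
    racemization catalyst + impurity → spent catalyst (k = 2.50 × 10⁵ M⁻¹ min⁻¹)
    free catalyst ⇌ dormant form (K = 2.10, k = 0.00970 min⁻¹)

In ochre at 2.50 h, coupling partner at 37.1% and free catalyst at 40.2% of their charges make the coupling constant 0.0115 min⁻¹, smaller than the racemization constant of 0.0151 min⁻¹, so the balance excess, which read 36.0% late in midnight, another flask at an earlier time, stands at 19.0% in ochre. In violet at 5.00 h it is 12.3%. In the neighbour flask with 0.17 mM of racemization catalyst, the same ratio gives 10.0%, and the computed excess there is 10.3%.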